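**Retrosynthetic overview**
1. Target ⇒ C3 desilylation, outer-face epoxidation of the C1=C10 ring alkene and O8 acylation with (2S,3S)-epoxyangelic acid (from angelic acid by reduction, Sharpless epoxidation and oxidation) lead back to an 8-hydroxy α-methylene lactone.
2. The γ-lactone (second ring made) ⇒ C7 alkylation of a C6 ketone with tert-butyl bromoacetate, C6 reduction, ring closure and C13 methylenation.
3. The ten-membered carbocycle (first ring made) ⇒ anionic oxy-Cope ring expansion that makes C8–C9 and cuts C1–C6. It rests on the C6 oxygen lying 1,5 to the C1=C10 alkene in the ten-membered ring, and on C1–C6, C9, C10, C14 and C15 coinciding with the ten carbons of carvone (the carvone carbonyl oxygen becomes O3).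
4. The rearrangement substrate ⇒ enone 6 (from (R)-carvone by Luche reduction, Mitsunobu inversion, silylation and oxidation of the ring allylic CH2) plus a lithium (PMB-oxy)acetylide made from 4-methoxybenzyl alcohol and trichloroethylene, then trans-hydroalumination to the E enol ether.
5. Ring order: carvone six-membered ring → ten-membered carbocycle → γ-lactone → ring epoxide; the side-chain epoxide arrives with the acid.

Key step: step 9

Remark: germacrane numbering is used from compound 15 on, α/β refer to the usual germacranolide drawing with H-7 α, and the target is read from its SMILES as 1R,3S,6R,7R,8R,10R, 4Z, with a (2S,3S)-epoxyangelate.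

**Step 1**
Reactants: 1 (R)-(−)-carvone
Product: 2 (1R,5R)-2-methyl-5-(prop-1-en-2-yl)cyclohex-2-en-1-ol (cis-carveol)
Conditions: NaBH4, CeCl3·7H2O, MeOH, −20 °C
Reagents that add atoms: none
Why: Luche 1,2-reduction of the enone; hydride should enter on the face that leaves the new hydroxyl cis to the isopropenyl group (1R), as is usual for carvone.

**Step 2**
Reactants: 2 cis-carveol
Product: 3 (1S,5R)-2-methyl-5-(prop-1-en-2-yl)cyclohex-2-en-1-yl 4-nitrobenzoate
Conditions: 4-nitrobenzoic acid, PPh3, DIAD, THF, 0 °C → rt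
Reagents that add atoms: 4-nitrobenzoic acid, O=C(O)c1ccc(cc1)[N+](=O)[O-]
Why: Mitsunobu esterification displaces the activated allylic oxygen by SN2 with inversion, which sets C1 as S (the future C3 of the target).

**Step 3**
Reactants: 3 trans-carveyl 4-nitrobenzoate
Product: 4 (1S,5R)-2-methyl-5-(prop-1-en-2-yl)cyclohex-2-en-1-ol (trans-carveol)
Conditions: K2CO3 (cat.), MeOH, rt
Reagents that add atoms: none
Why: Base-catalysed transesterification cleaves the acyl–oxygen bond, so the carbinol configuration is untouched.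

**Step 4**
Reactants: 4 trans-carveol
Product: 5 tert-butyldimethylsilyl ether of (1S,5R)-trans-carveol
Conditions: TBSCl, imidazole, DMF, rt
Reagents that add atoms: tert-butyldimethylsilyl chloride, CC(C)(C)[Si](C)(C)Cl
Why: Standard silylation of a secondary allylic alcohol; the TBS group has to last until the final step.

**Step 5**
Reactants: 5 trans-carveol TBS ether
Product: 6 (4S,6R)-4-(tert-butyldimethylsilyloxy)-3-methyl-6-(prop-1-en-2-yl)cyclohex-2-en-1-one
Conditions: Rh2(cap)4 (cat.), t-BuOOH, K2CO3, CH2Cl2, rt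
Reagents that add atoms: tert-butyl hydroperoxide, CC(C)(C)OO
Why: Dirhodium-caprolactamate allylic oxidation turns the only secondary allylic CH2 of the ring alkene into the enone carbonyl; the isopropenyl group and the silyloxy-bearing methine are expected to react more slowly, and no stereocentre is touched.

**Step 6**
Reactants: 7 4-methoxybenzyl alcohol; 8 trichloroethylene
Product: 10 4-methoxybenzyl (E)-1,2-dichlorovinyl ether, via potassium 4-methoxybenzyl oxide 9 (not isolated)
Conditions: KH, THF, 0 °C; then trichloroethylene, −50 °C → rt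
Reagents that add atoms: none
Why: Alkoxide addition to dichloroacetylene formed in the flask (dichlorovinyl ether synthesis for ynol ethers); anti addition gives the E ether.

**Step 7**
Reactants: 6 enone; 10 dichlorovinyl ether
Product: 12 (1R,4S,6R)-4-(tert-butyldimethylsilyloxy)-1-[(4-methoxybenzyloxy)ethynyl]-3-methyl-6-(prop-1-en-2-yl)cyclohex-2-en-1-ol, via lithium alkoxyacetylide 11 (not isolated)
Conditions: 10, n-BuLi (2.0 equiv), THF, −78 °C; then 6, −78 °C; aq. NH4Cl
Reagents that add atoms: none
Why: Elimination and Cl–Li exchange give the lithium ynol-ether acetylide, which adds 1,2 to the enone on the face anti to the neighbouring isopropenyl group (as hydride and vinyl reagents do with 6-isopropenylcyclohexenones), setting the carbinol as R with the two unsaturated arms trans.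

**Step 8**
Reactants: 12 propargylic alcohol
Product: 13 (1R,4S,6R)-4-(tert-butyldimethylsilyloxy)-1-[(E)-2-(4-methoxybenzyloxy)vinyl]-3-methyl-6-(prop-1-en-2-yl)cyclohex-2-en-1-ol
Conditions: LiAlH4, THF, 0 °C → rt; Rochelle salt work-up; chromatography on Et3N-washed silica
Reagents that add atoms: none
Why: Alkoxide-directed trans-hydroalumination of the propargylic alkyne delivers hydride to the proximal carbon, and protonolysis of the vinyl–aluminium bond gives the E enol ether without touching a stereocentre.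

**Step 9**
Reactants: 13 E-enol ether carbinol
Product: 16 (3S,8R)-3β-(tert-butyldimethylsilyloxy)-8β-(4-methoxybenzyloxy)germacra-1(10)E,4Z-dien-6-one, via potassium alkoxide 14 (not isolated), via potassium dienolate 15 (not isolated)
Conditions: KH, 18-crown-6, THF, 0 → 20 °C; then transfer into AcOH/THF at −78 °C
Reagents that add atoms: none
Why: The crown-separated potassium alkoxide undergoes a concerted [3,3] shift in which C8–C9 forms while C1–C6 breaks, and the resulting C6/C7 enolate is protonated at C7 in the cold; the closest known reaction is the anionic oxy-Cope rearrangement of trans-1,2-dialkenylcyclohexanols to (E)-cyclodec-5-enones. The ten-membered ring is not closed end to end but arises by four-atom expansion of the cyclohexene through a six-centre chair array, so no high dilution is needed. The new C8 stereocentre is set by that chair: with both cyclohexene ring bonds equatorial and the E enol ether placing the PMB-oxy group pseudo-equatorial, the (1R,6R) substrate should give 8R. The same equatorial ring bonds give the 1(10)E alkene, and the cis ring alkene of the cyclohexene is carried over unchanged as 4Z. The step needs chair over boat, which the trans arrangement of the two arms from step 7 secures, and it needs the β-alkoxy enolate to survive, which short reaction time and the cold acid quench are meant to ensure.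

**Step 10**
Reactants: 16 dienone; 17 tert-butyl bromoacetate
Product: 19 tert-butyl 3β-(tert-butyldimethylsilyloxy)-8β-(4-methoxybenzyloxy)-6-oxo-13-norgermacra-1(10)E,4Z-dien-12-oate (7α-H; 7R), via lithium enolate 18 (not isolated)
Conditions: LDA, THF, −78 °C; then BrCH2CO2t-Bu, −78 → −40 °C
Reagents that add atoms: none
Why: Kinetic α′-deprotonation at C7 (C5 carries no sp3 hydrogen) and enolate alkylation; lithium chelation between the enolate oxygen and O8 should hold the C8–O bond in the enolate plane, so the electrophile enters from the ring periphery anti to the C8–C9 bond and sets C7 as R.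

**Step 11**
Reactants: 19 keto ester
Product: 20 tert-butyl 6α-hydroxy-3β-(tert-butyldimethylsilyloxy)-8β-(4-methoxybenzyloxy)-13-norgermacra-1(10)E,4Z-dien-12-oate (6β-H, 7α-H)
Conditions: NaBH4, CeCl3·7H2O, MeOH/THF, −78 → −30 °C
Reagents that add atoms: none
Why: Luche 1,2-reduction of the cis-enone; hydride is expected on the outer face of the C6 carbonyl, which gives the 6R alcohol with H-6 trans to H-7.

**Step 12**
Reactants: 20 hydroxy ester
Product: 21 3β-(tert-butyldimethylsilyloxy)-8β-(4-methoxybenzyloxy)-13-norgermacra-1(10)E,4Z-dien-12,6α-olide (trans-fused)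
Conditions: KOt-Bu (cat.), THF, 0 °C
Reagents that add atoms: none
Why: Alkoxide-catalysed intramolecular transesterification (5-exo-trig lactonisation) closes the γ-lactone without acid, which the 1(10),4-diene would not tolerate; no stereocentre changes.

**Step 13**
Reactants: 21 lactone
Product: 23 13-(dimethylamino)-3β-(tert-butyldimethylsilyloxy)-8β-(4-methoxybenzyloxy)germacra-1(10)E,4Z-dien-12,6α-olide (C11 epimers), via lactone lithium enolate 22 (not isolated)
Conditions: LDA, THF, −78 °C; then Eschenmoser's salt, −78 °C → rt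
Reagents that add atoms: N,N-dimethylmethyleneiminium iodide, C=[N+](C)C.[I-]
Why: Mannich aminomethylation of the lactone enolate at C11; the C11 configuration is of no consequence because the centre becomes sp2 in step 15.

**Step 14**
Reactants: 23 Mannich base
Product: 24 trimethylammonium iodide of 23
Conditions: MeI, MeOH, rt; evaporation
Reagents that add atoms: iodomethane, CI
Why: Menshutkin quaternisation turns the amine into a leaving group.

**Step 15**
Reactants: 24 ammonium iodide
Product: 25 3β-(tert-butyldimethylsilyloxy)-8β-(4-methoxybenzyloxy)germacra-1(10)E,4Z,11(13)-trien-12,6α-olide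
Conditions: NaHCO3 (aq.), CH2Cl2, rt
Reagents that add atoms: none
Why: E1cB (Hofmann-type) loss of trimethylamine from the β-ammonio lactone gives the α-methylene lactone under conditions too mild to touch the ethers.

**Step 16**
Reactants: 25 PMB ether
Product: 26 8β-hydroxy-3β-(tert-butyldimethylsilyloxy)germacra-1(10)E,4Z,11(13)-trien-12,6α-olide
Conditions: DDQ, CH2Cl2/pH 7 buffer, 0 °C
Reagents that add atoms: none
Why: Oxidative cleavage of the PMB ether by hydride abstraction from the benzylic position; the neutral buffer keeps the free 8-hydroxyl from attacking the lactone, and the silyl ether and alkenes are inert.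

**Step 17**
Reactants: 27 angelic acid
Product: 28 (Z)-2-methylbut-2-en-1-ol
Conditions: LiAlH4, Et2O, 0 °C → rt
Reagents that add atoms: none
Why: Hydride reduction of the acid to the allylic alcohol proceeds without Z/E isomerisation.

**Step 18**
Reactants: 28 (Z)-2-methylbut-2-en-1-ol
Product: 29 (2R,3S)-(2,3-dimethyloxiran-2-yl)methanol
Conditions: Ti(Oi-Pr)4, D-(−)-diisopropyl tartrate, t-BuOOH, 4 Å MS, CH2Cl2, −20 °C
Reagents that add atoms: tert-butyl hydroperoxide, CC(C)(C)OO
Why: Sharpless asymmetric epoxidation; the D-(−)-tartrate delivers oxygen to the face opposite to the one that gives (2S)-epoxy alcohols with L-(+)-tartrate, so the syn addition to the Z alkene should give the 2R,3S epoxy alcohol.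

**Step 19**
Reactants: 29 epoxy alcohol
Product: 30 (2S,3S)-2,3-dimethyloxirane-2-carboxylic acid ((2S,3S)-epoxyangelic acid)
Conditions: TEMPO (cat.), PhI(OAc)2, MeCN/H2O, rt
Reagents that add atoms: water, O
Why: Oxoammonium oxidation of the primary alcohol through the aldehyde hydrate gives the acid under near-neutral conditions that spare the epoxide; the 2R→2S change is only a change of CIP priorities.

**Step 20**
Reactants: 26 8-alcohol; 30 (2S,3S)-epoxyangelic acid
Product: 32 8β-[(2S,3S)-2,3-dimethyloxirane-2-carbonyloxy]-3β-(tert-butyldimethylsilyloxy)germacra-1(10)E,4Z,11(13)-trien-12,6α-olide, via mixed anhydride 31 (not isolated)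
Conditions: 30, 2,4,6-trichlorobenzoyl chloride, Et3N, THF, rt; then 26, DMAP, toluene, rt
Reagents that add atoms: none
Why: Yamaguchi esterification; DMAP attacks the less shielded aliphatic carbonyl of the mixed anhydride and the hindered secondary alcohol is acylated with retention at C8.

**Step 21**
Reactants: 32 ester
Product: 33 (1R,10R)-1β,10α-epoxide of 32
Conditions: mCPBA, NaHCO3, CH2Cl2, 0 °C
Reagents that add atoms: 3-chloroperoxybenzoic acid, O=C(OO)c1cccc(Cl)c1
Why: Prilezhaev epoxidation of the most electron-rich alkene (the 4Z alkene is deactivated by two allylic C–O bonds and C11=C13 is electron-poor); the E alkene stands perpendicular to the ring and only its outer face is open, which in the usual conformer with C14 on the β face should give the trans 1R,10R epoxide.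

**Step 22**
Reactants: 33 silyl ether
Product: 34 target, 3β-hydroxy-8β-[(2S,3S)-epoxyangeloyloxy]-1β,10α-epoxygermacra-4Z,11(13)-dien-12,6α-olide (1R,3S,6R,7R,8R,10R)
Conditions: TBAF, AcOH (1:1), THF, 0 °C → rt
Reagents that add atoms: none
Why: Fluoride-induced desilylation, buffered so that neither the two epoxides, the ester nor the α-methylene lactone are attacked.

**Compound list**
1 | (R)-(−)-carvone | CC1=CC[C@H](CC1=O)C(C)=C | starting material
2 | (1R,5R)-cis-carveol | CC1=CC[C@H](C[C@H]1O)C(C)=C | intermediate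
3 | (1S,5R)-trans-carveyl 4-nitrobenzoate | CC1=CC[C@H](C[C@@H]1OC(=O)c2ccc(cc2)[N+](=O)[O-])C(C)=C | intermediate
4 | (1S,5R)-trans-carveol | CC1=CC[C@H](C[C@@H]1O)C(C)=C | intermediate
5 | (1S,5R)-trans-carveol TBS ether | CC1=CC[C@H](C[C@@H]1O[Si](C)(C)C(C)(C)C)C(C)=C | intermediate
6 | (4S,6R)-4-(TBS-oxy)-3-methyl-6-(prop-1-en-2-yl)cyclohex-2-en-1-one | CC1=CC(=O)[C@@H](C(C)=C)C[C@@H]1O[Si](C)(C)C(C)(C)C | intermediate
7 | 4-methoxybenzyl alcohol | COc1ccc(CO)cc1 | starting material
8 | trichloroethylene | ClC=C(Cl)Cl | starting material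
9 | potassium 4-methoxybenzyl oxide (not isolated) | COc1ccc(C[O-])cc1.[K+] | intermediate
10 | 4-methoxybenzyl (E)-1,2-dichlorovinyl ether | COc1ccc(CO/C(Cl)=C\Cl)cc1 | intermediate
11 | lithium (4-methoxybenzyloxy)acetylide (not isolated) | [Li]C#COCc1ccc(OC)cc1 | intermediate
12 | (1R,4S,6R)-4-(TBS-oxy)-1-[(4-methoxybenzyloxy)ethynyl]-3-methyl-6-(prop-1-en-2-yl)cyclohex-2-en-1-ol | CC1=C[C@](O)(C#COCc2ccc(OC)cc2)[C@@H](C(C)=C)C[C@@H]1O[Si](C)(C)C(C)(C)C | intermediate
13 | (1R,4S,6R)-4-(TBS-oxy)-1-[(E)-2-(4-methoxybenzyloxy)vinyl]-3-methyl-6-(prop-1-en-2-yl)cyclohex-2-en-1-ol | CC1=C[C@](O)(/C=C/OCc2ccc(OC)cc2)[C@@H](C(C)=C)C[C@@H]1O[Si](C)(C)C(C)(C)C | intermediate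
14 | potassium alkoxide of 13 (not isolated) | CC1=C[C@]([O-])(/C=C/OCc2ccc(OC)cc2)[C@@H](C(C)=C)C[C@@H]1O[Si](C)(C)C(C)(C)C.[K+] | intermediate
15 | potassium C6/C7 dienolate of 16 (not isolated) | C1/C=C(\C)C[C@@H](OCc2ccc(OC)cc2)/C=C(\[O-])/C=C(/C)[C@H]1O[Si](C)(C)C(C)(C)C.[K+] | intermediate
16 | (3S,8R)-3β-(TBS-oxy)-8β-(4-methoxybenzyloxy)germacra-1(10)E,4Z-dien-6-one | O=C1/C=C(/C)[C@@H](O[Si](C)(C)C(C)(C)C)C/C=C(\C)C[C@@H](OCc2ccc(OC)cc2)C1 | intermediate
17 | tert-butyl bromoacetate | CC(C)(C)OC(=O)CBr | starting material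
18 | lithium C6/C7 enolate of 16 (not isolated) | C1/C=C(\C)C[C@@H](OCc2ccc(OC)cc2)/C=C(\O[Li])/C=C(/C)[C@H]1O[Si](C)(C)C(C)(C)C | intermediate
19 | tert-butyl 3β-(TBS-oxy)-8β-(PMB-oxy)-6-oxo-13-norgermacra-1(10)E,4Z-dien-12-oate (7R) | O=C1/C=C(/C)[C@@H](O[Si](C)(C)C(C)(C)C)C/C=C(\C)C[C@@H](OCc2ccc(OC)cc2)[C@H]1CC(=O)OC(C)(C)C | intermediate
20 | tert-butyl 6α-hydroxy-3β-(TBS-oxy)-8β-(PMB-oxy)-13-norgermacra-1(10)E,4Z-dien-12-oate | O[C@@H]1/C=C(/C)[C@@H](O[Si](C)(C)C(C)(C)C)C/C=C(\C)C[C@@H](OCc2ccc(OC)cc2)[C@H]1CC(=O)OC(C)(C)C | intermediate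
21 | 3β-(TBS-oxy)-8β-(PMB-oxy)-13-norgermacra-1(10)E,4Z-dien-12,6α-olide | O=C1O[C@@H]2/C=C(/C)[C@@H](O[Si](C)(C)C(C)(C)C)C/C=C(\C)C[C@@H](OCc3ccc(OC)cc3)[C@H]2C1 | intermediate
22 | lithium enolate of lactone 21 (not isolated) | [Li]OC=1O[C@@H]2/C=C(/C)[C@@H](O[Si](C)(C)C(C)(C)C)C/C=C(\C)C[C@@H](OCc3ccc(OC)cc3)[C@H]2C=1 | intermediate
23 | 13-(dimethylamino)-3β-(TBS-oxy)-8β-(PMB-oxy)germacra-1(10)E,4Z-dien-12,6α-olide (C11 epimers) | O=C1O[C@@H]2/C=C(/C)[C@@H](O[Si](C)(C)C(C)(C)C)C/C=C(\C)C[C@@H](OCc3ccc(OC)cc3)[C@H]2C1CN(C)C | intermediate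
24 | trimethylammonium iodide of 23 | O=C1O[C@@H]2/C=C(/C)[C@@H](O[Si](C)(C)C(C)(C)C)C/C=C(\C)C[C@@H](OCc3ccc(OC)cc3)[C@H]2C1C[N+](C)(C)C.[I-] | intermediate
25 | 3β-(TBS-oxy)-8β-(PMB-oxy)germacra-1(10)E,4Z,11(13)-trien-12,6α-olide | C=C1C(=O)O[C@@H]2/C=C(/C)[C@@H](O[Si](C)(C)C(C)(C)C)C/C=C(\C)C[C@@H](OCc3ccc(OC)cc3)[C@@H]12 | intermediate
26 | 8β-hydroxy-3β-(TBS-oxy)germacra-1(10)E,4Z,11(13)-trien-12,6α-olide | C=C1C(=O)O[C@@H]2/C=C(/C)[C@@H](O[Si](C)(C)C(C)(C)C)C/C=C(\C)C[C@@H](O)[C@@H]12 | intermediate
27 | angelic acid | C/C=C(/C)C(=O)O | starting material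
28 | (Z)-2-methylbut-2-en-1-ol | C/C=C(/C)CO | intermediate
29 | (2R,3S)-(2,3-dimethyloxiran-2-yl)methanol | OC[C@@]1(C)O[C@H]1C | intermediate
30 | (2S,3S)-2,3-dimethyloxirane-2-carboxylic acid | OC(=O)[C@@]1(C)O[C@H]1C | intermediate
31 | (2S,3S)-epoxyangelic 2,4,6-trichlorobenzoic anhydride (not isolated) | O=C(OC(=O)[C@@]1(C)O[C@H]1C)c2c(Cl)cc(Cl)cc2Cl | intermediate
32 | 8β-[(2S,3S)-epoxyangeloyloxy]-3β-(TBS-oxy)germacra-1(10)E,4Z,11(13)-trien-12,6α-olide | C=C1C(=O)O[C@@H]2/C=C(/C)[C@@H](O[Si](C)(C)C(C)(C)C)C/C=C(\C)C[C@@H](OC(=O)[C@@]3(C)O[C@H]3C)[C@@H]12 | intermediate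
33 | (1R,10R)-1β,10α-epoxide of 32 | C=C1C(=O)O[C@@H]2/C=C(/C)[C@@H](O[Si](C)(C)C(C)(C)C)C[C@H]3O[C@]3(C)C[C@@H](OC(=O)[C@@]3(C)O[C@H]3C)[C@@H]12 | intermediate
34 | CNP0268255.2 | C=C1C(=O)O[C@@H]2/C=C(/C)[C@@H](O)C[C@H]3O[C@]3(C)C[C@@H](OC(=O)[C@@]3(C)O[C@H]3C)[C@@H]12 | target

**Step count**
Total: 22 steps (18 on the line from carvone, 1 for the acetylide precursor, 3 for the acid).
Longest linear sequence: 18 steps (1 → 34 through steps 1–5, 7–16 and 20–22).

**Three steps most likely to fail**

Step 9. The enolate formed by the rearrangement can expel 4-methoxybenzyl oxide by E1cB before it is protonated, and a boat array would erode the C8 and C1(10) geometry. The fallback sets out from 13 and returns at 16. The rearrangement is run warm so that the elimination goes to completion and gives 3β-(TBS-oxy)germacra-1(10)E,4Z,7E-trien-6-one F1. Copper-catalysed conjugate borylation (CuCl, NaOt-Bu, a Josiphos-type ligand, B2pin2, MeOH, THF) should then attack C8, the only enone β-carbon that still carries a hydrogen, to give the 8β-(pinacolboryl) ketone F2; the ligand antipode that delivers 8R would be chosen by trying both. Oxidation with NaBO3·4H2O, with retention, gives the 8β-hydroxy ketone F3, and 4-methoxybenzyl trichloroacetimidate with catalytic La(OTf)3 returns 16. In this fallback C8 is set by the catalyst and no longer by the chair.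

Step 10. Facial selectivity at C7 may be poor, and during deprotonation the enolate may lose the C8 ether or form by γ-deprotonation instead.

Step 11. Hydride may be delivered to the inner face of the C6 carbonyl, which would give the 6-epimer and then a cis-fused lactone. The fallback sets out from 19 and returns at 21. The epimeric tert-butyl 6β-hydroxy ester F4 is inverted by a Mitsunobu reaction (4-nitrobenzoic acid, PPh3, DIAD) to the tert-butyl 6α-(4-nitrobenzoyloxy) ester F5. Methanolysis with K2CO3 then frees the 6α-alkoxide, which closes onto the tert-butyl ester to give 21.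

**Further compounds**
F1 | step 9 | 3β-(TBS-oxy)germacra-1(10)E,4Z,7E-trien-6-one | O=C1/C=C(/C)[C@@H](O[Si](C)(C)C(C)(C)C)C/C=C(\C)C/C=C/1
F2 | step 9 | (8R)-3β-(TBS-oxy)-8β-(4,4,5,5-tetramethyl-1,3,2-dioxaborolan-2-yl)germacra-1(10)E,4Z-dien-6-one | O=C1/C=C(/C)[C@@H](O[Si](C)(C)C(C)(C)C)C/C=C(\C)C[C@@H](B2OC(C)(C)C(C)(C)O2)C1
F3 | step 9 | (8R)-8β-hydroxy-3β-(TBS-oxy)germacra-1(10)E,4Z-dien-6-one | O=C1/C=C(/C)[C@@H](O[Si](C)(C)C(C)(C)C)C/C=C(\C)C[C@@H](O)C1
F4 | step 11 | tert-butyl 6β-hydroxy-3β-(TBS-oxy)-8β-(PMB-oxy)-13-norgermacra-1(10)E,4Z-dien-12-oate (6S) | O[C@H]1/C=C(/C)[C@@H](O[Si](C)(C)C(C)(C)C)C/C=C(\C)C[C@@H](OCc2ccc(OC)cc2)[C@H]1CC(=O)OC(C)(C)C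
F5 | step 11 | tert-butyl 6α-(4-nitrobenzoyloxy)-3β-(TBS-oxy)-8β-(PMB-oxy)-13-norgermacra-1(10)E,4Z-dien-12-oate (6R) | O=C(O[C@@H]1/C=C(/C)[C@@H](O[Si](C)(C)C(C)(C)C)C/C=C(\C)C[C@@H](OCc2ccc(OC)cc2)[C@H]1CC(=O)OC(C)(C)C)c3ccc(cc3)[N+](=O)[O-]
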